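**Retrosynthetic overview**
1. The 36-membered lactone is the only ring made. It is closed by a double Stille "stitch" of bis(dienyl iodide) 42 with (E)-Bu3SnCH=CHSnBu3, which forms C5–C6, C7–C8 and the pentaene in one operation; the C1–O35 ester is made intermolecularly beforehand (no macrolactonisation, no macro-olefination).
2. The two dienyl iodides come from acid 40 (C1–C5; Wittig, Takai) and from cross-metathesis then Takai on the allyl terminus (C8–C11).
3. The C11–C35 chain is joined at C21 by a one-flask silyl-dithiane linchpin coupling of epoxide A (C11–C20) with epoxide B (C22–C35). C27 is a second dithiane, and C23/C25 come from (S,S)-diepoxypentane.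
4. Epoxide A: C15/C17 from statin building block 1, C13 by catalytic allylation, C19 by hydrolytic kinetic resolution. C35 comes from (S)-isopropyloxirane.
5. Ring order: the syn-acetonide ring arrives with 1; the macrocycle is formed in step 24; all protecting groups fall in step 25.

Assumption: the target is made in the open-chain hydroxy-ketone form drawn (it may equilibrate with internal hemiketals), and 1, 10, 14, 24 and 43 are taken as catalogue chemicals.

Convention: locants C1–C35 are those of the target (C1 = lactone carbonyl, C35 = isopropyl carbinol). TBS = tert-butyldimethylsilyl, PMB = 4-methoxybenzyl.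

**Route**

Step 1
Reactants: 1 tert-butyl 2-[(4R,6R)-6-(cyanomethyl)-2,2-dimethyl-1,3-dioxan-4-yl]acetate
Product: 2 2-[(4R,6S)-6-(2-hydroxyethyl)-2,2-dimethyl-1,3-dioxan-4-yl]acetonitrile
Conditions: LiBH4 (3 equiv), MeOH (3 equiv), THF, 0 → 50 °C
Reagents that add atoms: none
Why: Chemoselective borohydride reduction of the ester to the primary alcohol (future C13) leaves the nitrile and the acetonide untouched and involves no stereocentre.

Step 2
Reactants: 2 primary alcohol + 3 allyl acetate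
Product: 4 2-[(4R,6S)-6-[(2S)-2-hydroxypent-4-en-1-yl]-2,2-dimethyl-1,3-dioxan-4-yl]acetonitrile
Conditions: [Ir(cod)Cl]2 (2.5 mol %), (S)-Cl,MeO-BIPHEP (5 mol %), 4-chloro-3-nitrobenzoic acid (10 mol %), Cs2CO3 (20 mol %), THF, 100 °C, sealed tube
Reagents that add atoms: none
Why: Krische transfer-hydrogenative allylation from the alcohol oxidation level, in which the cyclometallated iridium catalyst dehydrogenates the alcohol and allylates the transient aldehyde under catalyst control, the (S)-ligand giving the 13S carbinol (the same facial sense by which it converts propane-1,3-diol into the (S,S)-diol).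

Step 3
Reactants: 4 homoallylic alcohol
Product: 5 2-[(4R,6R)-6-[(2S)-2-(tert-butyldimethylsilyloxy)pent-4-en-1-yl]-2,2-dimethyl-1,3-dioxan-4-yl]acetonitrile
Conditions: TBSCl (1.3 equiv), imidazole (2.5 equiv), DMF, rt
Reagents that add atoms: tert-butyldimethylsilyl chloride CC(C)(C)[Si](C)(C)Cl
Why: Standard silylation of the secondary alcohol, needed because the later organolithium steps do not tolerate a free hydroxyl.

Step 4
Reactants: 5 silyl ether nitrile
Product: 6 C19 aldehyde 2-[(4S,6R)-6-[(2S)-2-(tert-butyldimethylsilyloxy)pent-4-en-1-yl]-2,2-dimethyl-1,3-dioxan-4-yl]acetaldehyde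
Conditions: i-Bu2AlH (1.3 equiv), CH2Cl2, −78 °C; then aq. KNaC4H4O6, rt
Reagents that add atoms: water O
Why: Partial hydride reduction of the nitrile to the N-aluminio imine and hydrolysis gives the aldehyde without touching the silyl ether, acetonide or alkene.

Step 5
Reactants: 6 C19 aldehyde
Product: 8 C19-epimeric terminal epoxide (about 1:1), via lithium chlorohydrin alkoxide 7 (not isolated)
Conditions: ClCH2I (1.5 equiv), n-BuLi (1.4 equiv), THF, −78 °C → rt
Reagents that add atoms: chloroiodomethane ClCI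
Why: Chloromethyllithium generated in situ adds to the aldehyde faster than it enolises it and the chlorohydrin alkoxide closes to the oxirane on warming (Matteson-type epoxide homologation), without facial control at C19.

Step 6
Reactants: 8 C19-epimeric epoxide
Product: 9 epoxide A (4S,6R)-2,2-dimethyl-4-[[(2R)-oxiran-2-yl]methyl]-6-[(2S)-2-(tert-butyldimethylsilyloxy)pent-4-en-1-yl]-1,3-dioxane
Conditions: (R,R)-(salen)Co(OAc) (trivalent cobalt; salen = N,N′-bis(3,5-di-tert-butylsalicylidene)cyclohexane-1,2-diaminate) (2 mol %), H2O (0.55 equiv), THF, 0 °C → rt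
Reagents that add atoms: none
Why: Jacobsen hydrolytic kinetic resolution, in which the (R,R)-catalyst hydrates only the epimer with an S oxirane carbon and leaves the 19R epoxide, so C19 is fixed by catalyst control (ceiling 50 %).

Step 7
Reactants: 10 1,5-dichloropentane-2,4-dione
Product: 11 (2S,4S)-1,5-dichloropentane-2,4-diol
Conditions: H2 (80 atm), RuCl2[(R)-BINAP] (0.1 mol %), MeOH, 50 °C; recrystallise
Reagents that add atoms: none
Why: Noyori asymmetric hydrogenation of a 1,3-diketone, where two catalyst-controlled reductions give the C2-symmetric anti diol (the double reduction raises the ee, and the minor meso diol is removed by crystallisation).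

Step 8
Reactants: 11 dichlorodiol
Product: 12 (2S,4S)-1,2:4,5-diepoxypentane
Conditions: KOH (powdered, 4 equiv), Et2O, 0 °C → rt
Reagents that add atoms: none
Why: Double Williamson ring closure at the CH2Cl carbons leaves both carbinol centres untouched, giving the C2-symmetric bis-electrophile that will become C22–C26.

Step 9
Reactants: 13 1-bromo-6-chlorohexane + 14 (S)-2-isopropyloxirane
Product: 16 (3R)-10-chloro-2-methyldecan-3-ol, via 6-chlorohexylmagnesium bromide 15 (not isolated)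
Conditions: 13, Mg, THF, rt; then CuI (10 mol %), 14, −30 → 0 °C; H2O
Reagents that add atoms: none
Why: Magnesium inserts selectively into the C–Br bond and the copper-catalysed Grignard opens the epoxide at its CH2 terminus (SN2), so the centre of 14 becomes C35 untouched (R after the priority change).

Step 10
Reactants: 16 chloro alcohol
Product: 17 1-[[(3R)-10-chloro-2-methyldecan-3-yl]oxymethyl]-4-methoxybenzene
Conditions: NaH, 4-methoxybenzyl chloride, Bu4NI (5 mol %), THF/DMF, 0 °C → rt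
Reagents that add atoms: 4-methoxybenzyl chloride COc1ccc(CCl)cc1
Why: Williamson etherification gives O35 a protecting group that survives organolithiums and can later be removed oxidatively in the presence of silyl ethers and the acetonide.

Step 11
Reactants: 17 PMB ether chloride + 18 1,3-dithiane
Product: 20 2-[(8R)-8-(4-methoxybenzyloxy)-9-methyldecyl]-1,3-dithiane, via 2-lithio-1,3-dithiane 19 (not isolated)
Conditions: 18, n-BuLi, THF, −30 °C; then 17, HMPA, −78 °C → rt, 16 h
Reagents that add atoms: none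
Why: Corey–Seebach alkylation of the dithiane anion by the primary chloride installs C27 as a masked ketone.

Step 12
Reactants: 20 alkyl dithiane + 12 (2S,4S)-diepoxypentane
Product: 22 (2S)-1-[2-[(8R)-8-(4-methoxybenzyloxy)-9-methyldecyl]-1,3-dithian-2-yl]-3-[(2S)-oxiran-2-yl]propan-2-ol, via lithiated dithiane 21 (not isolated)
Conditions: t-BuLi (1.05 equiv), THF/HMPA (10:1), −78 °C, 5 min; then 12 (3 equiv), −78 → −30 °C; H2O
Reagents that add atoms: none
Why: Dithiane umpolung, in which the 2-lithio-2-alkyl dithiane opens one CH2 terminus of the diepoxide (both ends identical, excess 12 suppresses double opening), so C25 and C23 are taken unchanged from 12.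

Step 13
Reactants: 22 epoxy alcohol
Product: 23 epoxide B (25-O-TBS ether of 22)
Conditions: TBSCl (1.5 equiv), imidazole (3 equiv), DMAP (0.1 equiv), DMF, 40 °C
Reagents that add atoms: tert-butyldimethylsilyl chloride CC(C)(C)[Si](C)(C)Cl
Why: Silylation under non-Lewis-acidic conditions protects O25 without opening the terminal epoxide.

Step 14
Reactants: 24 2-(tert-butyldimethylsilyl)-1,3-dithiane + 9 epoxide A + 23 epoxide B
Product: 28 C11–C35 bis-dithiane C23 alcohol, via 2-lithio-2-silyl dithiane 25 (not isolated), via C19 lithium alkoxide 26 (not isolated), via C21 lithio dithiane 27 (not isolated)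
Conditions: 24, t-BuLi, Et2O, −78 → −45 °C; 9, Et2O, −78 → −25 °C; then 23, HMPA (4 equiv), Et2O/THF, −78 °C → rt; H2O
Reagents that add atoms: none
Why: Smith-type anion relay (linchpin) coupling, in which the silyl dithiane anion opens epoxide A at C20, HMPA triggers the 1,4-Brook shift of silicon from C21 to O19, and the new C21 anion opens epoxide B at C22, so C19 (R) and C23 (S) come directly from the two epoxides and O19 emerges already silylated.

Step 15
Reactants: 28 C23 alcohol
Product: 29 23-O-TBS ether of 28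
Conditions: TBSOTf (1.5 equiv), 2,6-lutidine (3 equiv), CH2Cl2, −78 → 0 °C
Reagents that add atoms: tert-butyldimethylsilyl triflate CC(C)(C)[Si](C)(C)OS(=O)(=O)C(F)(F)F
Why: The hindered C23 hydroxyl flanked by two dithiane-bearing arms needs the silyl triflate, and it must be capped to prevent hemiketal formation and competing acylation later.

Step 16
Reactants: 29 bis-dithiane
Product: 30 C21,C27 diketone
Conditions: MeI (20 equiv), CaCO3 (10 equiv), MeCN/H2O (9:1), 45 °C, 16 h
Reagents that add atoms: water O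
Why: S-Methylation and buffered hydrolysis unmask both ketones under near-neutral conditions that spare the silyl ethers, acetonide, PMB ether and alkene, and it is done before any polyene exists.

Step 17
Reactants: 30 diketone PMB ether
Product: 31 C35 alcohol
Conditions: DDQ (1.5 equiv), CH2Cl2/aq. NaH2PO4–Na2HPO4 buffer pH 7 (10:1), 0 °C → rt
Reagents that add atoms: none
Why: Oxidative PMB cleavage frees only O35 and is placed after dithiane removal because DDQ would attack the dithianes.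

Step 18
Reactants: 31 terminal alkene + 32 (E)-crotonaldehyde
Product: 33 (E)-enal (C9 aldehyde)
Conditions: second-generation Hoveyda–Grubbs catalyst (H2IMes)Cl2Ru=CH(C6H4-2-OiPr) (5 mol %), 32 (5 equiv), CH2Cl2, 40 °C
Reagents that add atoms: none
Why: Olefin cross-metathesis of an unhindered terminal alkene with an enal is E-selective (thermodynamic control) and tolerates the free alcohol and ketones, fixing the C10=C11 geometry.

Step 19
Reactants: 33 enal
Product: 34 (8E,10E)-dienyl iodide C35 alcohol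
Conditions: CrCl2 (8 equiv), CHI3 (3 equiv), THF/1,4-dioxane (1:6), 0 °C → rt, dark
Reagents that add atoms: iodoform IC(I)I
Why: Takai iodo-olefination is selective for the aldehyde over the two ketones and gives the E alkenyl iodide (C8=C9).

Step 20
Reactants: 35 2,2-dimethoxyacetaldehyde + 36 ethyl 2-(triphenylphosphoranylidene)propanoate
Product: 38 ethyl (E)-2-methyl-4-oxobut-2-enoate, via acetal ester 37 (not isolated)
Conditions: CH2Cl2, rt, 12 h; then 2 M HCl, THF, rt
Reagents that add atoms: water O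
Why: Wittig olefination with the stabilised α-methyl ylide gives the (E)-trisubstituted enoate (C2=C3) and mild acid hydrolysis of the acetal frees the C4 aldehyde.

Step 21
Reactants: 38 enal ester
Product: 39 ethyl (2E,4E)-5-iodo-2-methylpenta-2,4-dienoate
Conditions: CrCl2 (6 equiv), CHI3 (2 equiv), THF, 0 °C
Reagents that add atoms: iodoform IC(I)I
Why: Takai iodo-olefination of the aldehyde gives the E alkenyl iodide (C4=C5) without touching the enoate.

Step 22
Reactants: 39 iododienoate ester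
Product: 40 (2E,4E)-5-iodo-2-methylpenta-2,4-dienoic acid
Conditions: LiOH (3 equiv), THF/MeOH/H2O (3:1:1), rt; then 1 M HCl to pH 3
Reagents that add atoms: lithium hydroxide [Li+].[OH-]
Why: Simple saponification; the dienyl iodide is stable to aqueous hydroxide at room temperature.

Step 23
Reactants: 34 dienyl iodide alcohol + 40 iododienoic acid
Product: 42 bis(dienyl iodide) ester, via mixed anhydride 41 (not isolated)
Conditions: 40, 2,4,6-trichlorobenzoyl chloride (1.5 equiv), Et3N (2 equiv), THF, rt; then 34, DMAP (0.5 equiv), toluene, rt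
Reagents that add atoms: none
Why: Intermolecular Yamaguchi esterification acylates the hindered C35 alcohol with retention at C35, and the acid has no sp3 γ-hydrogen so it cannot deconjugate.

Step 24
Reactants: 42 bis(dienyl iodide) ester + 43 (E)-1,2-bis(tributylstannyl)ethene
Product: 45 protected macrolide, via mono-coupled stannyl triene 44 (not isolated)
Conditions: Pd(MeCN)2Cl2 (20 mol %), i-Pr2NEt (2 equiv), DMF/THF (1:1), 1 mM in 42, 43 (1.1 equiv) added over 12 h, 25 °C, dark
Reagents that add atoms: none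
Why: Stille "stitching" macrocyclisation, in which zerovalent palladium formed in situ couples one alkenyl iodide with one tin terminus intermolecularly and then closes the 36-membered ring by the second, intramolecular Stille coupling at high dilution, both with retention of alkene geometry, so the all-E pentaene and the ring form together and no stereocentre is touched.

Step 25
Reactants: 45 protected macrolide
Product: 46 target macrolide CNP0167014.1
Conditions: HF (48 % aq.), MeCN/THF (4:1), 0 °C → rt, polypropylene flask, dark; NaHCO3 quench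
Reagents that add atoms: none
Why: Aqueous HF cleaves the four silyl ethers and hydrolyses the acetonide in one operation without base (which would cause retro-aldol or elimination of the β-hydroxy ketones) and without alcohol solvent (which would form mixed ketals).

**Compound list**

1 | tert-butyl 2-[(4R,6R)-6-(cyanomethyl)-2,2-dimethyl-1,3-dioxan-4-yl]acetate (atorvastatin side-chain nitrile; syn acetonide) | N#CC[C@@H]1C[C@H](CC(=O)OC(C)(C)C)OC(C)(C)O1 | starting material
2 | 2-[(4R,6S)-6-(2-hydroxyethyl)-2,2-dimethyl-1,3-dioxan-4-yl]acetonitrile | N#CC[C@@H]1C[C@H](CCO)OC(C)(C)O1 | intermediate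
3 | allyl acetate | CC(=O)OCC=C | starting material
4 | 2-[(4R,6S)-6-[(2S)-2-hydroxypent-4-en-1-yl]-2,2-dimethyl-1,3-dioxan-4-yl]acetonitrile | N#CC[C@@H]1C[C@H](C[C@@H](O)CC=C)OC(C)(C)O1 | intermediate
5 | 2-[(4R,6R)-6-[(2S)-2-(tert-butyldimethylsilyloxy)pent-4-en-1-yl]-2,2-dimethyl-1,3-dioxan-4-yl]acetonitrile | N#CC[C@@H]1C[C@H](C[C@@H](O[Si](C)(C)C(C)(C)C)CC=C)OC(C)(C)O1 | intermediate
6 | 2-[(4S,6R)-6-[(2S)-2-(tert-butyldimethylsilyloxy)pent-4-en-1-yl]-2,2-dimethyl-1,3-dioxan-4-yl]acetaldehyde (C19 aldehyde) | O=CC[C@@H]1C[C@H](C[C@@H](O[Si](C)(C)C(C)(C)C)CC=C)OC(C)(C)O1 | intermediate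
7 | lithium alkoxide of the C19/C20 chlorohydrin (1-chloro-3-(dioxan-4-yl)propan-2-olate, both C19 epimers; not isolated) | [Li]OC(CCl)C[C@@H]1C[C@H](C[C@@H](O[Si](C)(C)C(C)(C)C)CC=C)OC(C)(C)O1 | intermediate
8 | 4-(oxiran-2-ylmethyl) dioxane, about 1:1 at the oxirane carbon (C19), other centres as in 6 | C1OC1C[C@@H]2C[C@H](C[C@@H](O[Si](C)(C)C(C)(C)C)CC=C)OC(C)(C)O2 | intermediate
9 | epoxide A: (4S,6R)-2,2-dimethyl-4-[[(2R)-oxiran-2-yl]methyl]-6-[(2S)-2-(tert-butyldimethylsilyloxy)pent-4-en-1-yl]-1,3-dioxane | C1O[C@@H]1C[C@@H]2C[C@H](C[C@@H](O[Si](C)(C)C(C)(C)C)CC=C)OC(C)(C)O2 | intermediate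
10 | 1,5-dichloropentane-2,4-dione | ClCC(=O)CC(=O)CCl | starting material
11 | (2S,4S)-1,5-dichloropentane-2,4-diol | ClC[C@@H](O)C[C@H](O)CCl | intermediate
12 | (2S,4S)-1,2:4,5-diepoxypentane | C1O[C@H]1C[C@H]1CO1 | intermediate
13 | 1-bromo-6-chlorohexane | ClCCCCCCBr | starting material
14 | (S)-2-isopropyloxirane | CC(C)[C@H]1CO1 | starting material
15 | 6-chlorohexylmagnesium bromide (not isolated) | ClCCCCCC[Mg]Br | intermediate
16 | (3R)-10-chloro-2-methyldecan-3-ol | ClCCCCCCC[C@H](C(C)C)O | intermediate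
17 | 1-[[(3R)-10-chloro-2-methyldecan-3-yl]oxymethyl]-4-methoxybenzene | ClCCCCCCC[C@H](C(C)C)OCc1ccc(OC)cc1 | intermediate
18 | 1,3-dithiane | C1CSCSC1 | starting material
19 | 2-lithio-1,3-dithiane (not isolated) | [Li]C1SCCCS1 | intermediate
20 | 2-[(8R)-8-(4-methoxybenzyloxy)-9-methyldecyl]-1,3-dithiane (C27–C35) | S1CCCSC1CCCCCCC[C@H](C(C)C)OCc2ccc(OC)cc2 | intermediate
21 | 2-lithio derivative of 20 (not isolated) | [Li]C1(SCCCS1)CCCCCCC[C@H](C(C)C)OCc2ccc(OC)cc2 | intermediate
22 | (2S)-1-[2-[(8R)-8-(4-methoxybenzyloxy)-9-methyldecyl]-1,3-dithian-2-yl]-3-[(2S)-oxiran-2-yl]propan-2-ol (C22–C35; 25-OH) | C1O[C@H]1C[C@H](O)CC2(SCCCS2)CCCCCCC[C@H](C(C)C)OCc3ccc(OC)cc3 | intermediate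
23 | epoxide B: 25-O-TBS ether of 22 | C1O[C@H]1C[C@H](O[Si](C)(C)C(C)(C)C)CC2(SCCCS2)CCCCCCC[C@H](C(C)C)OCc3ccc(OC)cc3 | intermediate
24 | 2-(tert-butyldimethylsilyl)-1,3-dithiane | CC(C)(C)[Si](C)(C)C1SCCCS1 | starting material
25 | 2-lithio-2-(tert-butyldimethylsilyl)-1,3-dithiane (not isolated) | CC(C)(C)[Si](C)(C)C1([Li])SCCCS1 | intermediate
26 | adduct of 25 with 9: C19 lithium alkoxide, 2-silyl dithiane at C21 (not isolated) | C=CC[C@H](O[Si](C)(C)C(C)(C)C)C[C@H]2C[C@@H](C[C@@H](O[Li])CC3([Si](C)(C)C(C)(C)C)SCCCS3)OC(C)(C)O2 | intermediate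
27 | Brook-shifted species: 19-OTBS, 2-lithio dithiane at C21 (not isolated) | C=CC[C@H](O[Si](C)(C)C(C)(C)C)C[C@H]2C[C@@H](C[C@@H](O[Si](C)(C)C(C)(C)C)CC3([Li])SCCCS3)OC(C)(C)O2 | intermediate
28 | C11–C35 chain: terminal alkene (C11=CH2), 13-OTBS, 15,17-O-isopropylidene (syn), 19-OTBS, 1,3-dithiane-2,2-diyl at C21 and C27, 23-OH, 25-OTBS, 35-OPMB; centres spatially as in the target | C=CC[C@H](O[Si](C)(C)C(C)(C)C)C[C@H]2C[C@@H](C[C@@H](O[Si](C)(C)C(C)(C)C)CC3(SCCCS3)C[C@@H](O)C[C@H](O[Si](C)(C)C(C)(C)C)CC4(SCCCS4)CCCCCCC[C@H](C(C)C)OCc5ccc(OC)cc5)OC(C)(C)O2 | intermediate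
29 | 23-O-TBS ether of 28 | C=CC[C@H](O[Si](C)(C)C(C)(C)C)C[C@H]2C[C@@H](C[C@@H](O[Si](C)(C)C(C)(C)C)CC3(SCCCS3)C[C@@H](O[Si](C)(C)C(C)(C)C)C[C@H](O[Si](C)(C)C(C)(C)C)CC4(SCCCS4)CCCCCCC[C@H](C(C)C)OCc5ccc(OC)cc5)OC(C)(C)O2 | intermediate
30 | C21,C27 diketone (both dithianes of 29 replaced by C=O) | C=CC[C@H](O[Si](C)(C)C(C)(C)C)C[C@H]2C[C@@H](C[C@@H](O[Si](C)(C)C(C)(C)C)CC(=O)C[C@@H](O[Si](C)(C)C(C)(C)C)C[C@H](O[Si](C)(C)C(C)(C)C)CC(=O)CCCCCCC[C@H](C(C)C)OCc3ccc(OC)cc3)OC(C)(C)O2 | intermediate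
31 | C35 alcohol (30 without PMB) | C=CC[C@H](O[Si](C)(C)C(C)(C)C)C[C@H]2C[C@@H](C[C@@H](O[Si](C)(C)C(C)(C)C)CC(=O)C[C@@H](O[Si](C)(C)C(C)(C)C)C[C@H](O[Si](C)(C)C(C)(C)C)CC(=O)CCCCCCC[C@H](C(C)C)O)OC(C)(C)O2 | intermediate
32 | (E)-crotonaldehyde | C/C=C/C=O | starting material
33 | (10E)-enal: C9 aldehyde, C10=C11, otherwise as 31 | O=C/C=C/C[C@H](O[Si](C)(C)C(C)(C)C)C[C@H]2C[C@@H](C[C@@H](O[Si](C)(C)C(C)(C)C)CC(=O)C[C@@H](O[Si](C)(C)C(C)(C)C)C[C@H](O[Si](C)(C)C(C)(C)C)CC(=O)CCCCCCC[C@H](C(C)C)O)OC(C)(C)O2 | intermediate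
34 | (8E,10E)-8-iodo diene (C8–C35) with free 35-OH | I/C=C/C=C/C[C@H](O[Si](C)(C)C(C)(C)C)C[C@H]2C[C@@H](C[C@@H](O[Si](C)(C)C(C)(C)C)CC(=O)C[C@@H](O[Si](C)(C)C(C)(C)C)C[C@H](O[Si](C)(C)C(C)(C)C)CC(=O)CCCCCCC[C@H](C(C)C)O)OC(C)(C)O2 | intermediate
35 | 2,2-dimethoxyacetaldehyde | COC(OC)C=O | starting material
36 | ethyl 2-(triphenylphosphoranylidene)propanoate | CCOC(=O)C(C)=P(c1ccccc1)(c1ccccc1)c1ccccc1 | starting material
37 | ethyl (E)-4,4-dimethoxy-2-methylbut-2-enoate (not isolated) | CCOC(=O)/C(C)=C/C(OC)OC | intermediate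
38 | ethyl (E)-2-methyl-4-oxobut-2-enoate | CCOC(=O)/C(C)=C/C=O | intermediate
39 | ethyl (2E,4E)-5-iodo-2-methylpenta-2,4-dienoate | CCOC(=O)/C(C)=C/C=C/I | intermediate
40 | (2E,4E)-5-iodo-2-methylpenta-2,4-dienoic acid | OC(=O)/C(C)=C/C=C/I | intermediate
41 | mixed anhydride of 40 with 2,4,6-trichlorobenzoic acid (not isolated) | O=C(OC(=O)/C(C)=C/C=C/I)c1c(Cl)cc(Cl)cc1Cl | intermediate
42 | bis(dienyl iodide): 34 acylated at O35 by 40 | I/C=C/C=C/C[C@H](O[Si](C)(C)C(C)(C)C)C[C@H]2C[C@@H](C[C@@H](O[Si](C)(C)C(C)(C)C)CC(=O)C[C@@H](O[Si](C)(C)C(C)(C)C)C[C@H](O[Si](C)(C)C(C)(C)C)CC(=O)CCCCCCC[C@H](C(C)C)OC(=O)/C(C)=C/C=C/I)OC(C)(C)O2 | intermediate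
43 | (E)-1,2-bis(tributylstannyl)ethene | CCCC[Sn](CCCC)(CCCC)/C=C/[Sn](CCCC)(CCCC)CCCC | starting material
44 | mono-coupled species: C1–C7 trienoate with Bu3Sn on C7, C8 iodide still in place (not isolated) | I/C=C/C=C/C[C@H](O[Si](C)(C)C(C)(C)C)C[C@H]2C[C@@H](C[C@@H](O[Si](C)(C)C(C)(C)C)CC(=O)C[C@@H](O[Si](C)(C)C(C)(C)C)C[C@H](O[Si](C)(C)C(C)(C)C)CC(=O)CCCCCCC[C@H](C(C)C)OC(=O)/C(C)=C/C=C/C=C/[Sn](CCCC)(CCCC)CCCC)OC(C)(C)O2 | intermediate
45 | protected macrolide: 13,19,23,25-tetra-O-TBS, 15,17-O-isopropylidene | C\C1=C/C=C/C=C/C=C/C=C/C[C@H](O[Si](C)(C)C(C)(C)C)C[C@H]2C[C@@H](C[C@@H](O[Si](C)(C)C(C)(C)C)CC(=O)C[C@@H](O[Si](C)(C)C(C)(C)C)C[C@H](O[Si](C)(C)C(C)(C)C)CC(=O)CCCCCCC[C@H](C(C)C)OC1=O)OC(C)(C)O2 | intermediate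
46 | CNP0167014.1: (2E,4E,6E,8E,10E,13S,15S,17S,19R,23S,25S,35R)-13,15,17,19,23,25-hexahydroxy-2-methyl-21,27-dioxo-35-isopropyl 36-membered macrolactone | C\C1=C/C=C/C=C/C=C/C=C/C[C@H](O)C[C@H](O)C[C@H](O)C[C@@H](O)CC(=O)C[C@@H](O)C[C@H](O)CC(=O)CCCCCCC[C@H](C(C)C)OC1=O | target

**Summary**

Total steps: 25. Longest linear sequence: 15 steps (1 → 2 → 4 → 5 → 6 → 8 → 9 → 28 → 29 → 30 → 31 → 33 → 34 → 42 → 45 → 46).

Three steps most likely to fail:

Step 24 (three-component Stille stitching; oligomerisation or slow second coupling). The fallback sets out from 34 and returns at 45. Compound 34 is coupled with a fourfold excess of 43 (Pd2(dba)3, AsPh3, NMP, rt) to give the trienyl stannane alcohol F4. Yamaguchi acylation of F4 with 40 gives the stannane–iodide seco ester F5. F5 is then closed by a single, unimolecular Stille coupling at high dilution (Pd2(dba)3, AsPh3, i-Pr2NEt, DMF/THF) to give 45, so the ring closure no longer depends on a bimolecular first coupling.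

Step 14 (one-flask linchpin coupling; the relayed C21 anion may be quenched before it opens the hindered epoxide B). The fallback sets out from 23 (with 9 and 18) and returns at 29. 2-Lithio-1,3-dithiane 19 opens 23 at C22 (THF/HMPA) to give the C21-unsubstituted dithiane alcohol F1. TBSOTf/2,6-lutidine gives the bis-silyl ether F2. Deprotonation of F2 at C21 (t-BuLi, THF/HMPA, −78 °C) and opening of 9 gives the C19 alcohol F3, and silylation of F3 (TBSOTf, 2,6-lutidine) gives 29. This replaces the relay by two separate dithiane alkylations.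

Step 25 (acidic global deprotection of a pentaene bearing β-hydroxy ketones). The fallback sets out from 42 and returns at 46. Compound 42, which has no polyene yet, is treated with aqueous HF in MeCN to give the fully deprotected hexaol bis(dienyl iodide) F6. F6 is then stitched with 43 under the step 24 conditions (Stille coupling tolerates free hydroxyls) to give 46 directly, so the pentaene never sees acid.

Further compounds
F1 | step 14 | C21–C35 dithiane alcohol: 2-monosubstituted dithiane at C21, 23-OH, 25-OTBS, C27 dithiane, 35-OPMB | S1CCCSC1C[C@@H](O)C[C@H](O[Si](C)(C)C(C)(C)C)CC2(SCCCS2)CCCCCCC[C@H](C(C)C)OCc3ccc(OC)cc3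
F2 | step 14 | 23-O-TBS ether of F1 | S1CCCSC1C[C@@H](O[Si](C)(C)C(C)(C)C)C[C@H](O[Si](C)(C)C(C)(C)C)CC2(SCCCS2)CCCCCCC[C@H](C(C)C)OCc3ccc(OC)cc3
F3 | step 14 | C19 alcohol: as 29 but with free 19-OH | C=CC[C@H](O[Si](C)(C)C(C)(C)C)C[C@H]2C[C@@H](C[C@@H](O)CC3(SCCCS3)C[C@@H](O[Si](C)(C)C(C)(C)C)C[C@H](O[Si](C)(C)C(C)(C)C)CC4(SCCCS4)CCCCCCC[C@H](C(C)C)OCc5ccc(OC)cc5)OC(C)(C)O2
F4 | step 24 | (6E,8E,10E)-trienyl stannane (Bu3Sn on C6) with free 35-OH | CCCC[Sn](CCCC)(CCCC)/C=C/C=C/C=C/C[C@H](O[Si](C)(C)C(C)(C)C)C[C@H]2C[C@@H](C[C@@H](O[Si](C)(C)C(C)(C)C)CC(=O)C[C@@H](O[Si](C)(C)C(C)(C)C)C[C@H](O[Si](C)(C)C(C)(C)C)CC(=O)CCCCCCC[C@H](C(C)C)O)OC(C)(C)O2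
F5 | step 24 | stannane–iodide seco ester: F4 acylated at O35 by 40 | CCCC[Sn](CCCC)(CCCC)/C=C/C=C/C=C/C[C@H](O[Si](C)(C)C(C)(C)C)C[C@H]2C[C@@H](C[C@@H](O[Si](C)(C)C(C)(C)C)CC(=O)C[C@@H](O[Si](C)(C)C(C)(C)C)C[C@H](O[Si](C)(C)C(C)(C)C)CC(=O)CCCCCCC[C@H](C(C)C)OC(=O)/C(C)=C/C=C/I)OC(C)(C)O2
F6 | step 25 | fully deprotected bis(dienyl iodide): 13,15,17,19,23,25-hexaol, 21,27-diketone | I/C=C/C=C/C[C@H](O)C[C@H](O)C[C@H](O)C[C@@H](O)CC(=O)C[C@@H](O)C[C@H](O)CC(=O)CCCCCCC[C@H](C(C)C)OC(=O)/C(C)=C/C=C/I
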